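The dihydropyran ring of luzonoid A is cut at O2–C3 and C4–C5: O2–C3=C4(C11) is a propiolate unit set between the enol oxygen on C1 and C5, the β-carbon of a cyclopentenone whose carbonyl is C7. In one operation an oxa-Michael/Michael annulation of a 4-hydroxymethylene-cyclopentenone with methyl propiolate closes the 4H-pyran, brings in C3, C4 and C11, and sets C5 against the quaternary C8 carbinol. The precursor is (R)-5-hydroxy-4-(hydroxymethylidene)-5-(silyloxymethyl)cyclopent-2-enone, whose C8 centre comes from an asymmetric α-hydroxylation. Hydration of C1=C9, directed reduction of C7 and staged acylations finish the synthesis.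

Key step: step 7

Remark: ring atoms carry iridoid numbers (C1, O2, C3, C4, C5, C6, C7, C8, C9; C10 on C8, C11 on C4); β is the face of H-5 and H-9, so the target has 1β-O-acyl, 7β-O-acyl, 8α-OH and 8β-CH2OH.
Assumption: the antipode of the DBFOX ligand that delivers (S)-2 is used; the sense of induction is to be confirmed on 2 before scale-up.
Assumption: 14–18, 22 and 23 may be anomeric mixtures at C1, which is settled in step 16; their SMILES leave C1 open.

Step 1
Reactants: 1 tert-butyl 2-oxocyclopentane-1-carboxylate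
Product: 2 tert-butyl (S)-1-hydroxy-2-oxocyclopentane-1-carboxylate
Conditions: Ni(ClO4)2·6H2O (10 mol%), DBFOX/Ph (11 mol%), 4 Å MS, (±)-3-phenyl-2-(phenylsulfonyl)oxaziridine (1.2 equiv), CH2Cl2, rt
Reagents that add atoms: 3-phenyl-2-(phenylsulfonyl)oxaziridine, O=S(=O)(N1OC1c1ccccc1)c1ccccc1
Why: Chiral Lewis acid-catalysed electrophilic α-hydroxylation of a cyclic β-keto ester, in which the Ni(II)-bound enolate should be oxidised on one face only and so set the quaternary C8 carbinol as (S).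

Step 2
Reactants: 2 tert-butyl (S)-1-hydroxy-2-oxocyclopentane-1-carboxylate
Product: 3 (1R)-1-(hydroxymethyl)cyclopentane-1,2-diol (C2 epimers)
Conditions: LiAlH4 (excess), THF, 0 °C → reflux; Fieser work-up
Reagents that add atoms: none
Why: Exhaustive LiAlH4 reduction takes ketone and ester to the alcohol level; C8 is quaternary and cannot epimerise, and the new C7 carbinol centre is irrelevant because it is reoxidised in step 4.

Step 3
Reactants: 3 (1R)-1-(hydroxymethyl)cyclopentane-1,2-diol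
Product: 4 (1R)-1-{[(tert-butyldiphenylsilyl)oxy]methyl}cyclopentane-1,2-diol (C2 epimers)
Conditions: TBDPSCl (1.05 equiv), imidazole, DMF, 0 °C
Reagents that add atoms: tert-butyldiphenylsilyl chloride, CC(C)(C)[Si](Cl)(c1ccccc1)c1ccccc1
Why: Silylation with a bulky chlorosilane is selective for the primary hydroxyl over the secondary and tertiary ones.

Step 4
Reactants: 4 (1R)-1-{[(tert-butyldiphenylsilyl)oxy]methyl}cyclopentane-1,2-diol
Product: 5 (R)-2-{[(tert-butyldiphenylsilyl)oxy]methyl}-2-hydroxycyclopentan-1-one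
Conditions: IBX (1.5 equiv), DMSO, rt
Reagents that add atoms: none
Why: IBX oxidation of the secondary alcohol of a secondary/tertiary 1,2-diol should give the α-ketol without glycol cleavage.

Step 5
Reactants: 5 (R)-2-{[(tert-butyldiphenylsilyl)oxy]methyl}-2-hydroxycyclopentan-1-one
Product: 7 (R)-5-{[(tert-butyldiphenylsilyl)oxy]methyl}-5-(trimethylsilyloxy)cyclopent-2-en-1-one, via bis-TMS enol ether 6 (not isolated)
Conditions: TMSOTf (2.3 equiv), Et3N, CH2Cl2, 0 °C; then Pd(OAc)2 (1.1 equiv), MeCN, rt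
Reagents that add atoms: trimethylsilyl triflate, C[Si](C)(C)OS(=O)(=O)C(F)(F)F
Why: Saegusa–Ito dehydrogenation, in which soft enolisation can only go towards C6 (C8 is quaternary) and caps the tertiary hydroxyl as its TMS ether, and Pd(II) then turns the enol silane into the C5=C6 enone.

Step 6
Reactants: 7 (R)-5-{[(tert-butyldiphenylsilyl)oxy]methyl}-5-(trimethylsilyloxy)cyclopent-2-en-1-one; 8 trimethyl orthoformate
Product: 11 (5R)-5-{[(tert-butyldiphenylsilyl)oxy]methyl}-5-hydroxy-4-[(E)-hydroxymethylidene]cyclopent-2-en-1-one, via silyloxydiene 9 (not isolated), via dimethyl acetal 10 (not isolated)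
Conditions: TMSOTf (1.3 equiv), i-Pr2NEt (1.2 equiv), CH2Cl2, −78 → 0 °C; HC(OMe)3 (1.5 equiv), −78 °C; then 1 M aq. HCl–THF, rt
Reagents that add atoms: water, O
Why: Vinylogous Mukaiyama reaction, in which the enone can be enolised only at the γ-CH2 (C9), the 1-silyloxydiene should take up the dialkoxycarbenium ion at its γ-terminus C9 to restore the conjugated enone, and aqueous acid then unmasks the aldehyde (which rests as the conjugated enol) and cleaves the tertiary TMS ether; the transient C9 centre is lost on enolisation.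

Step 7
Reactants: 11 (5R)-5-{[(tert-butyldiphenylsilyl)oxy]methyl}-5-hydroxy-4-[(E)-hydroxymethylidene]cyclopent-2-en-1-one; 12 methyl propiolate
Product: 13 methyl (4aS,7R)-7-{[(tert-butyldiphenylsilyl)oxy]methyl}-7-hydroxy-6-oxo-4a,5,6,7-tetrahydrocyclopenta[c]pyran-4-carboxylate (4H-pyran with C1=C9 and C3=C4, C7 ketone, H-5β, 8α-OH)
Conditions: methyl propiolate (1.2 equiv), DABCO (20 mol%), MeCN, 0 °C → rt
Reagents that add atoms: none
Why: Proposed new method: DABCO turns the propiolate into a β-ammonium acrylate and the acidic enol into its enolate, whose oxygen on C1 adds to C3 (oxa-Michael); the resulting allenolate or ammonium enolate carries its nucleophilic C4 over C5 of the cross-conjugated enone and adds there (Michael), and loss of DABCO with protonation at C6 gives the 4H-pyran. The closest known reaction type is the amine- or phosphine-mediated oxa-Michael–Michael [4+2] annulation of o-hydroxyaryl enones with alkynoates to 4H-chromenes; here the C1=C9 enol double bond stands in for the arene, which has not been shown for an enolic vinylogous acid. The pyran ring closes by 6-exo-trig attack of C4 on C5, the C5=C6 bond being exocyclic to the new ring. The new stereocentre C5 is controlled by the quaternary C8: the tether must reach C5 perpendicular to the flat ring and should do so on the face of the small 8-OH, anti to the CH2OTBDPS group, which puts H-5 cis to C10. The step needs O- over C-attack of the ambident dienolate and ring closure before C4 is protonated; the hindered C9, amine catalysis (which favours O-vinylation of acidic hydroxyls), the cis placing of O2 and C5 on C1=C9, and the reversible re-addition of DABCO to any open β-enoloxyacrylate should secure both.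

Step 8
Reactants: 13 methyl (4aS,7R)-7-{[(tert-butyldiphenylsilyl)oxy]methyl}-7-hydroxy-6-oxo-4a,5,6,7-tetrahydrocyclopenta[c]pyran-4-carboxylate
Product: 14 methyl (4aS,7R,7aS)-7-{[(tert-butyldiphenylsilyl)oxy]methyl}-1,7-dihydroxy-6-oxo-1,4a,5,6,7,7a-hexahydrocyclopenta[c]pyran-4-carboxylate (cis-fused lactol)
Conditions: 1 M aq. HCl–THF (1:5), 0 °C → rt
Reagents that add atoms: water, O
Why: Acid-catalysed hydration of the electron-rich C1=C9 enol ether (C3=C4 is deactivated by the ester), in which protonation of C9 on the convex β-face and capture of the C1 oxocarbenium ion by water should give the cis-fused lactol, which is also the thermodynamic isomer (C1 anti to C10) reachable through the ring-opened aldehyde.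

Step 9
Reactants: 14 methyl (4aS,7R,7aS)-7-{[(tert-butyldiphenylsilyl)oxy]methyl}-1,7-dihydroxy-6-oxo-1,4a,5,6,7,7a-hexahydrocyclopenta[c]pyran-4-carboxylate
Product: 15 methyl (4aS,7R,7aS)-1-[(tert-butyldimethylsilyl)oxy]-7-{[(tert-butyldiphenylsilyl)oxy]methyl}-7-hydroxy-6-oxo-1,4a,5,6,7,7a-hexahydrocyclopenta[c]pyran-4-carboxylate
Conditions: TBSCl (1.2 equiv), imidazole, DMF, 0 °C
Reagents that add atoms: tert-butyldimethylsilyl chloride, CC(C)(C)[Si](C)(C)Cl
Why: Standard silylation caps the lactol hydroxyl as an anomeric silyl ether, which masks the latent aldehyde towards hydride, while the hindered tertiary 8-OH stays free.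

Step 10
Reactants: 15 methyl (4aS,7R,7aS)-1-[(tert-butyldimethylsilyl)oxy]-7-{[(tert-butyldiphenylsilyl)oxy]methyl}-7-hydroxy-6-oxo-1,4a,5,6,7,7a-hexahydrocyclopenta[c]pyran-4-carboxylate
Product: 16 methyl (4aS,6S,7R,7aS)-1-[(tert-butyldimethylsilyl)oxy]-7-{[(tert-butyldiphenylsilyl)oxy]methyl}-6,7-dihydroxy-1,4a,5,6,7,7a-hexahydrocyclopenta[c]pyran-4-carboxylate (7β-OH, trans to 8α-OH)
Conditions: Me4NBH(OAc)3 (5 equiv), MeCN–AcOH (1:1), −20 °C
Reagents that add atoms: none
Why: Hydroxyl-directed triacetoxyborohydride reduction (Evans–Saksena type), in which the tertiary 8α-OH binds boron and delivers hydride to the α-face of C7 to give the 7β-alcohol trans to 8-OH, while the β-CH2OTBDPS group shields the other face.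

Step 11
Reactants: 16 methyl (4aS,6S,7R,7aS)-1-[(tert-butyldimethylsilyl)oxy]-7-{[(tert-butyldiphenylsilyl)oxy]methyl}-6,7-dihydroxy-1,4a,5,6,7,7a-hexahydrocyclopenta[c]pyran-4-carboxylate
Product: 17 (4aS,6S,7R,7aS)-1-[(tert-butyldimethylsilyl)oxy]-7-{[(tert-butyldiphenylsilyl)oxy]methyl}-4-(hydroxymethyl)-1,4a,5,6,7,7a-hexahydrocyclopenta[c]pyran-6,7-diol
Conditions: DIBAL-H (6 equiv), CH2Cl2, −78 → −40 °C; Rochelle salt
Reagents that add atoms: none
Why: DIBAL-H reduction of the β-alkoxyacrylate ester should give the allylic C11 alcohol and leave the enol ether and the silyl acetal untouched.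

Step 12
Reactants: 17 (4aS,6S,7R,7aS)-1-[(tert-butyldimethylsilyl)oxy]-7-{[(tert-butyldiphenylsilyl)oxy]methyl}-4-(hydroxymethyl)-1,4a,5,6,7,7a-hexahydrocyclopenta[c]pyran-6,7-diol
Product: 18 (4aS,6S,7R,7aS)-1-[(tert-butyldimethylsilyl)oxy]-4,7-bis{[(tert-butyldiphenylsilyl)oxy]methyl}-1,4a,5,6,7,7a-hexahydrocyclopenta[c]pyran-6,7-diol
Conditions: TBDPSCl (1.1 equiv), imidazole, CH2Cl2, 0 °C
Reagents that add atoms: tert-butyldiphenylsilyl chloride, CC(C)(C)[Si](Cl)(c1ccccc1)c1ccccc1
Why: Selective silylation of the primary allylic hydroxyl over the hindered secondary 7-OH and the tertiary 8-OH.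

Step 13
Reactants: 19 (E)-4-hydroxycinnamic acid
Product: 21 (E)-3-{4-[(tert-butyldiphenylsilyl)oxy]phenyl}prop-2-enoic acid, via bis-silylated coumarate 20 (not isolated)
Conditions: TBDPSCl (2.2 equiv), imidazole, DMF, rt; then AcOH–THF–H2O, rt
Reagents that add atoms: tert-butyldiphenylsilyl chloride, CC(C)(C)[Si](Cl)(c1ccccc1)c1ccccc1
Why: Exhaustive silylation followed by mild aqueous acid hydrolysis of the labile silyl ester leaves the phenol protected and the acid free.

Step 14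
Reactants: 18 (4aS,6S,7R,7aS)-1-[(tert-butyldimethylsilyl)oxy]-4,7-bis{[(tert-butyldiphenylsilyl)oxy]methyl}-1,4a,5,6,7,7a-hexahydrocyclopenta[c]pyran-6,7-diol; 21 (E)-3-{4-[(tert-butyldiphenylsilyl)oxy]phenyl}prop-2-enoic acid
Product: 22 (4aS,6S,7R,7aS)-1-[(tert-butyldimethylsilyl)oxy]-4,7-bis{[(tert-butyldiphenylsilyl)oxy]methyl}-7-hydroxy-1,4a,5,6,7,7a-hexahydrocyclopenta[c]pyran-6-yl (E)-3-{4-[(tert-butyldiphenylsilyl)oxy]phenyl}prop-2-enoate
Conditions: EDC·HCl (2 equiv), DMAP, CH2Cl2, rt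
Reagents that add atoms: none
Why: Steglich esterification acylates the only reactive hydroxyl, the secondary 7-OH, with retention at C7, while the tertiary 8-OH does not react.

Step 15
Reactants: 22 (4aS,6S,7R,7aS)-1-[(tert-butyldimethylsilyl)oxy]-4,7-bis{[(tert-butyldiphenylsilyl)oxy]methyl}-7-hydroxy-1,4a,5,6,7,7a-hexahydrocyclopenta[c]pyran-6-yl (E)-3-{4-[(tert-butyldiphenylsilyl)oxy]phenyl}prop-2-enoate
Product: 23 (4aS,6S,7R,7aS)-4,7-bis{[(tert-butyldiphenylsilyl)oxy]methyl}-1,7-dihydroxy-1,4a,5,6,7,7a-hexahydrocyclopenta[c]pyran-6-yl (E)-3-{4-[(tert-butyldiphenylsilyl)oxy]phenyl}prop-2-enoate (lactol)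
Conditions: HF·pyridine, pyridine, THF, 0 °C
Reagents that add atoms: none
Why: Selective desilylation with buffered acidic fluoride, which should cleave the anomeric TBS ether (the lactol oxygen is the best leaving group and TBS the smallest silyl group) well before the primary TBDPS ethers or the aryl silyl ether.

Step 16
Reactants: 23 (4aS,6S,7R,7aS)-4,7-bis{[(tert-butyldiphenylsilyl)oxy]methyl}-1,7-dihydroxy-1,4a,5,6,7,7a-hexahydrocyclopenta[c]pyran-6-yl (E)-3-{4-[(tert-butyldiphenylsilyl)oxy]phenyl}prop-2-enoate; 24 3-methylbutanoic (isovaleric) anhydride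
Product: 25 (1S,4aS,6S,7R,7aS)-4,7-bis{[(tert-butyldiphenylsilyl)oxy]methyl}-7-hydroxy-1-[(3-methylbutanoyl)oxy]-1,4a,5,6,7,7a-hexahydrocyclopenta[c]pyran-6-yl (E)-3-{4-[(tert-butyldiphenylsilyl)oxy]phenyl}prop-2-enoate (tris-TBDPS luzonoid A)
Conditions: isovaleric anhydride (1.5 equiv), Et3N, DMAP (cat.), CH2Cl2, −20 → 0 °C
Reagents that add atoms: none
Why: DMAP-catalysed acylation of the lactol, the only acylable hydroxyl, whose anomers interconvert through the open form so that the acyl group should settle on the β-oxygen, pseudo-axial (anomeric effect) and anti to the quaternary C8, as in natural 1-O-substituted iridoids.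

Step 17
Reactants: 25 tris-TBDPS luzonoid A
Product: 26 luzonoid A
Conditions: TBAF (6 equiv), AcOH (6 equiv), THF, 0 °C → rt
Reagents that add atoms: none
Why: Fluoride-mediated global desilylation, buffered with acetic acid so that the anomeric ester should survive and the coumarate should not migrate to the freed 10-OH.

Compound list
1 | tert-butyl 2-oxocyclopentane-1-carboxylate | CC(C)(C)OC(=O)C1CCCC1=O | starting material
2 | tert-butyl (S)-1-hydroxy-2-oxocyclopentane-1-carboxylate | CC(C)(C)OC(=O)[C@]1(O)CCCC1=O | intermediate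
3 | (1R)-1-(hydroxymethyl)cyclopentane-1,2-diol (C2 epimers) | OC[C@]1(O)CCCC1O | intermediate
4 | (1R)-1-{[(tert-butyldiphenylsilyl)oxy]methyl}cyclopentane-1,2-diol (C2 epimers) | CC(C)(C)[Si](c1ccccc1)(c1ccccc1)OC[C@]1(O)CCCC1O | intermediate
5 | (R)-2-{[(tert-butyldiphenylsilyl)oxy]methyl}-2-hydroxycyclopentan-1-one | CC(C)(C)[Si](c1ccccc1)(c1ccccc1)OC[C@]1(O)CCCC1=O | intermediate
6 | (R)-tert-butyl{[1,2-bis(trimethylsilyloxy)cyclopent-2-en-1-yl]methoxy}diphenylsilane | CC(C)(C)[Si](c1ccccc1)(c1ccccc1)OC[C@]1(O[Si](C)(C)C)CCC=C1O[Si](C)(C)C | intermediate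
7 | (R)-5-{[(tert-butyldiphenylsilyl)oxy]methyl}-5-(trimethylsilyloxy)cyclopent-2-en-1-one | CC(C)(C)[Si](c1ccccc1)(c1ccccc1)OC[C@]1(O[Si](C)(C)C)CC=CC1=O | intermediate
8 | trimethyl orthoformate | COC(OC)OC | starting material
9 | (R)-tert-butyl{[1,2-bis(trimethylsilyloxy)cyclopenta-2,4-dien-1-yl]methoxy}diphenylsilane | CC(C)(C)[Si](c1ccccc1)(c1ccccc1)OC[C@]1(O[Si](C)(C)C)C=CC=C1O[Si](C)(C)C | intermediate
10 | (5R)-5-{[(tert-butyldiphenylsilyl)oxy]methyl}-4-(dimethoxymethyl)-5-(trimethylsilyloxy)cyclopent-2-en-1-one (C4 epimers) | CC(C)(C)[Si](c1ccccc1)(c1ccccc1)OC[C@]1(O[Si](C)(C)C)C(C(OC)OC)C=CC1=O | intermediate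
11 | (5R)-5-{[(tert-butyldiphenylsilyl)oxy]methyl}-5-hydroxy-4-[(E)-hydroxymethylidene]cyclopent-2-en-1-one | O/C=C1\C=CC(=O)[C@]1(O)CO[Si](c2ccccc2)(c2ccccc2)C(C)(C)C | intermediate
12 | methyl propiolate | C#CC(=O)OC | starting material
13 | methyl (4aS,7R)-7-{[(tert-butyldiphenylsilyl)oxy]methyl}-7-hydroxy-6-oxo-4a,5,6,7-tetrahydrocyclopenta[c]pyran-4-carboxylate | COC(=O)C1=COC=C2[C@@H]1CC(=O)[C@]2(O)CO[Si](c3ccccc3)(c3ccccc3)C(C)(C)C | intermediate
14 | methyl (4aS,7R,7aS)-7-{[(tert-butyldiphenylsilyl)oxy]methyl}-1,7-dihydroxy-6-oxo-1,4a,5,6,7,7a-hexahydrocyclopenta[c]pyran-4-carboxylate | OC1OC=C(C(=O)OC)[C@H]2CC(=O)[C@](O)(CO[Si](c3ccccc3)(c3ccccc3)C(C)(C)C)[C@@H]12 | intermediate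
15 | methyl (4aS,7R,7aS)-1-[(tert-butyldimethylsilyl)oxy]-7-{[(tert-butyldiphenylsilyl)oxy]methyl}-7-hydroxy-6-oxo-1,4a,5,6,7,7a-hexahydrocyclopenta[c]pyran-4-carboxylate | CC(C)(C)[Si](C)(C)OC1OC=C(C(=O)OC)[C@H]2CC(=O)[C@](O)(CO[Si](c3ccccc3)(c3ccccc3)C(C)(C)C)[C@@H]12 | intermediate
16 | methyl (4aS,6S,7R,7aS)-1-[(tert-butyldimethylsilyl)oxy]-7-{[(tert-butyldiphenylsilyl)oxy]methyl}-6,7-dihydroxy-1,4a,5,6,7,7a-hexahydrocyclopenta[c]pyran-4-carboxylate | CC(C)(C)[Si](C)(C)OC1OC=C(C(=O)OC)[C@H]2C[C@H](O)[C@](O)(CO[Si](c3ccccc3)(c3ccccc3)C(C)(C)C)[C@@H]12 | intermediate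
17 | (4aS,6S,7R,7aS)-1-[(tert-butyldimethylsilyl)oxy]-7-{[(tert-butyldiphenylsilyl)oxy]methyl}-4-(hydroxymethyl)-1,4a,5,6,7,7a-hexahydrocyclopenta[c]pyran-6,7-diol | CC(C)(C)[Si](C)(C)OC1OC=C(CO)[C@H]2C[C@H](O)[C@](O)(CO[Si](c3ccccc3)(c3ccccc3)C(C)(C)C)[C@@H]12 | intermediate
18 | (4aS,6S,7R,7aS)-1-[(tert-butyldimethylsilyl)oxy]-4,7-bis{[(tert-butyldiphenylsilyl)oxy]methyl}-1,4a,5,6,7,7a-hexahydrocyclopenta[c]pyran-6,7-diol | CC(C)(C)[Si](C)(C)OC1OC=C(CO[Si](c3ccccc3)(c3ccccc3)C(C)(C)C)[C@H]2C[C@H](O)[C@](O)(CO[Si](c3ccccc3)(c3ccccc3)C(C)(C)C)[C@@H]12 | intermediate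
19 | (E)-4-hydroxycinnamic acid | OC(=O)/C=C/c1ccc(O)cc1 | starting material
20 | tert-butyldiphenylsilyl (E)-3-{4-[(tert-butyldiphenylsilyl)oxy]phenyl}prop-2-enoate | CC(C)(C)[Si](c1ccccc1)(c1ccccc1)OC(=O)/C=C/c1ccc(O[Si](c2ccccc2)(c2ccccc2)C(C)(C)C)cc1 | intermediate
21 | (E)-3-{4-[(tert-butyldiphenylsilyl)oxy]phenyl}prop-2-enoic acid | OC(=O)/C=C/c1ccc(O[Si](c2ccccc2)(c2ccccc2)C(C)(C)C)cc1 | intermediate
22 | (4aS,6S,7R,7aS)-1-[(tert-butyldimethylsilyl)oxy]-4,7-bis{[(tert-butyldiphenylsilyl)oxy]methyl}-7-hydroxy-1,4a,5,6,7,7a-hexahydrocyclopenta[c]pyran-6-yl (E)-3-{4-[(tert-butyldiphenylsilyl)oxy]phenyl}prop-2-enoate | CC(C)(C)[Si](C)(C)OC1OC=C(CO[Si](c3ccccc3)(c3ccccc3)C(C)(C)C)[C@H]2C[C@H](OC(=O)/C=C/c3ccc(O[Si](c4ccccc4)(c4ccccc4)C(C)(C)C)cc3)[C@](O)(CO[Si](c3ccccc3)(c3ccccc3)C(C)(C)C)[C@@H]12 | intermediate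
23 | (4aS,6S,7R,7aS)-4,7-bis{[(tert-butyldiphenylsilyl)oxy]methyl}-1,7-dihydroxy-1,4a,5,6,7,7a-hexahydrocyclopenta[c]pyran-6-yl (E)-3-{4-[(tert-butyldiphenylsilyl)oxy]phenyl}prop-2-enoate | OC1OC=C(CO[Si](c3ccccc3)(c3ccccc3)C(C)(C)C)[C@H]2C[C@H](OC(=O)/C=C/c3ccc(O[Si](c4ccccc4)(c4ccccc4)C(C)(C)C)cc3)[C@](O)(CO[Si](c3ccccc3)(c3ccccc3)C(C)(C)C)[C@@H]12 | intermediate
24 | 3-methylbutanoic (isovaleric) anhydride | CC(C)CC(=O)OC(=O)CC(C)C | starting material
25 | (1S,4aS,6S,7R,7aS)-4,7-bis{[(tert-butyldiphenylsilyl)oxy]methyl}-7-hydroxy-1-[(3-methylbutanoyl)oxy]-1,4a,5,6,7,7a-hexahydrocyclopenta[c]pyran-6-yl (E)-3-{4-[(tert-butyldiphenylsilyl)oxy]phenyl}prop-2-enoate | CC(C)CC(=O)O[C@@H]1OC=C(CO[Si](c3ccccc3)(c3ccccc3)C(C)(C)C)[C@H]2C[C@H](OC(=O)/C=C/c3ccc(O[Si](c4ccccc4)(c4ccccc4)C(C)(C)C)cc3)[C@](O)(CO[Si](c3ccccc3)(c3ccccc3)C(C)(C)C)[C@@H]12 | intermediate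
26 | luzonoid A, (1S,4aS,6S,7R,7aS)-7-hydroxy-4,7-bis(hydroxymethyl)-1-[(3-methylbutanoyl)oxy]-1,4a,5,6,7,7a-hexahydrocyclopenta[c]pyran-6-yl (E)-3-(4-hydroxyphenyl)prop-2-enoate | CC(C)CC(=O)O[C@@H]1OC=C(CO)[C@H]2C[C@H](OC(=O)/C=C/c3ccc(O)cc3)[C@](O)(CO)[C@@H]12 | target

Total step count: 17. Longest linear sequence: 16 steps (steps 1–12 and 14–17; step 13 is a one-step side branch).

Steps most likely to fail

Step 7 (Proposed new method). The ambident dienolate may be alkylated at carbon (C6) instead of at the oxygen on C1. The C4 anion may also be protonated before it reaches C5, leaving an open β-enoloxyacrylate, or the tether may close on the wrong face of C5. The fallback sets out from 7 and comes back at 16, and builds the pyran ring by the de Mayo photoannulation, a known reaction type for iridoid lactols. From 7 the silyloxydiene 9 is formed as in step 6 and desilylated with TBAF/AcOH in THF at −78 °C, where kinetic protonation at C6 should give the β,γ-unsaturated ketol (R)-2-{[(tert-butyldiphenylsilyl)oxy]methyl}-2-hydroxycyclopent-3-en-1-one F1, with the alkene now at C5=C9. Directed reduction under the conditions of step 10 should give the trans-diol (1S,2R)-2-{[(tert-butyldiphenylsilyl)oxy]methyl}cyclopent-3-ene-1,2-diol F2. Irradiation of F2 (Pyrex-filtered mercury lamp, MeCN) with methyl diformylacetate F3, a known reagent obtained in one operation from methyl 3,3-dimethoxypropanoate (NaH, methyl formate; then aqueous acid), should add the enol across C5=C9 on the α-face, anti to C10, with the fully substituted carbon bonding to the less hindered C5. Retro-aldol opening of the cyclobutanol and lactol closure then give methyl (4aS,6S,7R,7aS)-7-{[(tert-butyldiphenylsilyl)oxy]methyl}-1,6,7-trihydroxy-1,4a,5,6,7,7a-hexahydrocyclopenta[c]pyran-4-carboxylate F4. Silylation of the lactol hydroxyl with TBSCl/imidazole, in preference to the hindered 7-OH, returns the route at 16.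

Step 6. The orthoformate-derived cation may attack the unhindered α-carbon C6 instead of the γ-carbon C9, which sits next to the quaternary C8, and the silyloxycyclopentadiene may dimerise before it is trapped. The fallback sets out from 7 and comes back at 11, and replaces the Lewis-acid Mukaiyama step by a thermodynamically driven aminomethylenation. Heating 7 with tert-butoxybis(dimethylamino)methane (Bredereck's reagent) in toluene should condense at the only acidic CH2 (C9) to the fully conjugated push–pull dienaminone (R,E)-5-{[(tert-butyldiphenylsilyl)oxy]methyl}-4-[(dimethylamino)methylidene]-5-(trimethylsilyloxy)cyclopent-2-en-1-one F5. Hydrolysis with 1 M aqueous HCl in THF exchanges the amine for hydroxyl, cleaves the TMS ether and gives 11.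

Step 15. The phenolic silyl ether may be lost alongside the anomeric one, or cleavage at the electron-poor anomeric oxygen may be so slow that the primary TBDPS ethers begin to fall off. The fallback sets out from 18 and comes back at 25, and changes the order of the acylations so that no aryl silyl ether is present when the anomeric group is removed. Treatment of 18 with TBAF/AcOH in THF at −20 °C should give the lactol (4aS,6S,7R,7aS)-4,7-bis{[(tert-butyldiphenylsilyl)oxy]methyl}-1,4a,5,6,7,7a-hexahydrocyclopenta[c]pyran-1,6,7-triol F6. Acylation with 24 (1.05 equiv), Et3N and catalytic DMAP at −40 °C should take the reactive lactol hydroxyl in preference to the hindered 7-OH and give (1S,4aS,6S,7R,7aS)-4,7-bis{[(tert-butyldiphenylsilyl)oxy]methyl}-6,7-dihydroxy-1,4a,5,6,7,7a-hexahydrocyclopenta[c]pyran-1-yl 3-methylbutanoate F7. Steglich esterification of F7 with 21 (EDC·HCl, DMAP) then gives 25.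

Further compounds
F1 | step 7 | (R)-2-{[(tert-butyldiphenylsilyl)oxy]methyl}-2-hydroxycyclopent-3-en-1-one | CC(C)(C)[Si](c1ccccc1)(c1ccccc1)OC[C@]1(O)C=CCC1=O
F2 | step 7 | (1S,2R)-2-{[(tert-butyldiphenylsilyl)oxy]methyl}cyclopent-3-ene-1,2-diol | C1C=C[C@@](O)(CO[Si](c2ccccc2)(c2ccccc2)C(C)(C)C)[C@H]1O
F3 | step 7 | methyl diformylacetate (methyl 2-formyl-3-oxopropanoate) | COC(=O)C(C=O)C=O
F4 | step 7 | methyl (4aS,6S,7R,7aS)-7-{[(tert-butyldiphenylsilyl)oxy]methyl}-1,6,7-trihydroxy-1,4a,5,6,7,7a-hexahydrocyclopenta[c]pyran-4-carboxylate | OC1OC=C(C(=O)OC)[C@H]2C[C@H](O)[C@](O)(CO[Si](c3ccccc3)(c3ccccc3)C(C)(C)C)[C@@H]12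
F5 | step 6 | (R,E)-5-{[(tert-butyldiphenylsilyl)oxy]methyl}-4-[(dimethylamino)methylidene]-5-(trimethylsilyloxy)cyclopent-2-en-1-one | CN(C)/C=C1\C=CC(=O)[C@]1(O[Si](C)(C)C)CO[Si](c2ccccc2)(c2ccccc2)C(C)(C)C
F6 | step 15 | (4aS,6S,7R,7aS)-4,7-bis{[(tert-butyldiphenylsilyl)oxy]methyl}-1,4a,5,6,7,7a-hexahydrocyclopenta[c]pyran-1,6,7-triol | OC1OC=C(CO[Si](c3ccccc3)(c3ccccc3)C(C)(C)C)[C@H]2C[C@H](O)[C@](O)(CO[Si](c3ccccc3)(c3ccccc3)C(C)(C)C)[C@@H]12
F7 | step 15 | (1S,4aS,6S,7R,7aS)-4,7-bis{[(tert-butyldiphenylsilyl)oxy]methyl}-6,7-dihydroxy-1,4a,5,6,7,7a-hexahydrocyclopenta[c]pyran-1-yl 3-methylbutanoate | CC(C)CC(=O)O[C@@H]1OC=C(CO[Si](c3ccccc3)(c3ccccc3)C(C)(C)C)[C@H]2C[C@H](O)[C@](O)(CO[Si](c3ccccc3)(c3ccccc3)C(C)(C)C)[C@@H]12
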